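## Ret­ro­syn­thet­ic over­view

1. Michaolide A ⇐ oxidation of a C9 boronate ⇐ ring contraction: the 14-membered carbocycle is closed last by a 1,2-metallate shift inside a 15-membered cyclic boronate complex. This forges C8–C9 and sets C9, starting from a seco compound with a C8 alkenyl-B(pin) and a C9 α-sulfinyl benzoate.
2. Seco compound ⇐ C1–C14 bond and the α-methylene lactone by divalent-chromium allylation of a β,γ-unsaturated aldehyde (east, C9–C14) with a 3-(bromomethyl)butenolide (west, C1–C8), then invertive acetylation at C14.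
3. West ⇐ butenolide (C2) by Nozaki–Hiyama–Kishi coupling/lactonisation of an epoxy aldehyde with a β-iodoacrylate; oxirane (C3, C4) by Sharpless epoxidation; C5 by catalytic asymmetric allylboration; C7=C8–B by cross-metathesis.
4. East ⇐ carboalumination/oxirane opening (11E alkene), then sparteine-mediated lithiation–sulfinylation (C9 carbenoid precursor).
5. Ring order: oxirane → butenolide (becomes the trans-fused α-methylene lactone at fragment union) → 14-membered carbocycle.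

Assumption: acetate 1 and silyl ether 14 are bought as such (acetyl and TBS are protecting groups); the stereochemical outcomes below are predictions from standard models, not experimental results.

Cembrane numbering is used throughout: C1 (lactone CH), C2 (lactone O–CH), C3/C4 oxirane (C18 methyl), C5 (OAc), C7=C8 (C19 methyl), C9 (OH), C11=C12 (C20 methyl), C14 (OAc), C15(=C17H2)–C16(=O). Target: 1R,2S,3S,4S,5R,9S,14R,7E,11E.

## Route

Step 1
Reactants: 1 (2E)-3-methyl-4-oxobut-2-en-1-yl acetate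
Product: 3 (2E,4R)-4-hydroxy-3-methylhepta-2,6-dien-1-yl acetate, via pinacol borate 2 (not isolated)
Conditions: allylB(pin) (1.3 equiv), (R)-TRIP (5 mol%), toluene, −30 °C; aq. NaHCO3
Reagents that add atoms: allylboronic acid pinacol ester, C=CCB1OC(C)(C)C(C)(C)O1
Why: Chiral phosphoric acid-catalysed asymmetric allylboration through a chair transition state adds allyl to the Re face of the enal and sets the C5 carbinol as R, leaving the allylic acetate untouched.

Step 2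
Reactants: 3 (2E,4R)-4-hydroxy-3-methylhepta-2,6-dien-1-yl acetate
Product: 4 (2E,4R)-3-methylhepta-2,6-diene-1,4-diyl diacetate
Conditions: Ac2O, pyridine, DMAP (cat.), CH2Cl2, 0 °C → rt
Reagents that add atoms: acetic anhydride, CC(=O)OC(C)=O
Why: DMAP-catalysed acylation installs the C5 acetate of the target with retention.

Step 3
Reactants: 4 (2E,4R)-3-methylhepta-2,6-diene-1,4-diyl diacetate
Product: 5 (2E,4R)-1-hydroxy-3-methylhepta-2,6-dien-4-yl acetate
Conditions: immobilised Candida antarctica lipase B, pH 7 phosphate buffer/acetone, 25 °C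
Reagents that add atoms: none
Why: Lipase-catalysed hydrolysis is selective for the unhindered primary allylic acetate over the secondary acetate flanked by two bulky residues, freeing the C2 hydroxyl only.

Step 4
Reactants: 5 (2E,4R)-1-hydroxy-3-methylhepta-2,6-dien-4-yl acetate
Product: 6 (1R)-1-[(2S,3S)-3-(hydroxymethyl)-2-methyloxiran-2-yl]but-3-en-1-yl acetate
Conditions: Ti(OiPr)4 (10 mol%), L-(+)-DET (12 mol%), t-BuOOH, 4 Å MS, CH2Cl2, −20 °C
Reagents that add atoms: tert-butyl hydroperoxide, CC(C)(C)OO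
Why: Sharpless asymmetric epoxidation of the E-trisubstituted primary allylic alcohol is reagent-controlled, and L-(+)-tartrate gives the (3S,4S) oxirane of the target (same sense as geraniol to (2S,3S)-epoxygeraniol), while the terminal alkene is inert.

Step 5
Reactants: 6 (1R)-1-[(2S,3S)-3-(hydroxymethyl)-2-methyloxiran-2-yl]but-3-en-1-yl acetate
Product: 7 (1R,3Z)-1-[(2S,3S)-3-(hydroxymethyl)-2-methyloxiran-2-yl]-4-(4,4,5,5-tetramethyl-1,3,2-dioxaborolan-2-yl)pent-3-en-1-yl acetate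
Conditions: isopropenylB(pin) (4 equiv), second-generation Hoveyda–Grubbs catalyst (5 mol%), CH2Cl2, 40 °C
Reagents that add atoms: isopropenylboronic acid pinacol ester, C=C(C)B1OC(C)(C)C(C)(C)O1
Why: Olefin cross-metathesis of the terminal alkene with the 1,1-disubstituted vinylboronate gives the trisubstituted alkenylboronate with boron trans to the chain (thermodynamic control), which fixes the later 7E geometry.

Step 6
Reactants: 7 (1R,3Z)-1-[(2S,3S)-3-(hydroxymethyl)-2-methyloxiran-2-yl]-4-(4,4,5,5-tetramethyl-1,3,2-dioxaborolan-2-yl)pent-3-en-1-yl acetate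
Product: 8 (1R,3Z)-1-[(2S,3R)-3-formyl-2-methyloxiran-2-yl]-4-(4,4,5,5-tetramethyl-1,3,2-dioxaborolan-2-yl)pent-3-en-1-yl acetate
Conditions: Dess–Martin periodinane, pyridine, CH2Cl2, 0 °C → rt
Reagents that add atoms: none
Why: Buffered Dess–Martin oxidation gives the epoxy aldehyde without touching the oxirane or the C–B bond (the C3 descriptor changes only through priorities).

Step 7
Reactants: 9 methyl propiolate
Product: 10 methyl (2Z)-2-(hydroxymethyl)-3-iodoprop-2-enoate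
Conditions: MgI2 (1.2 equiv), CH2O (monomer in CH2Cl2), CH2Cl2, 0 °C
Reagents that add atoms: formaldehyde, C=O; magnesium iodide (MgI2), [Mg+2].[I-].[I-]
Why: Iodo-aldol (β-iodo Morita–Baylis–Hillman) reaction, in which iodide conjugate addition to the ynoate and α-trapping by formaldehyde kinetically give the Z isomer with iodine cis to the ester.

Step 8
Reactants: 8 (1R,3Z)-1-[(2S,3R)-3-formyl-2-methyloxiran-2-yl]-4-(4,4,5,5-tetramethyl-1,3,2-dioxaborolan-2-yl)pent-3-en-1-yl acetate; 10 methyl (2Z)-2-(hydroxymethyl)-3-iodoprop-2-enoate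
Product: 12 (1R,3Z)-1-[(2S,3S)-3-[(2S)-4-(hydroxymethyl)-5-oxo-2,5-dihydrofuran-2-yl]-2-methyloxiran-2-yl]-4-(4,4,5,5-tetramethyl-1,3,2-dioxaborolan-2-yl)pent-3-en-1-yl acetate, via hydroxy ester 11 (not isolated)
Conditions: CrCl2 (5 equiv), NiCl2 (2 mol%), DMSO/THF, rt; then PPTS (cat.), CH2Cl2
Reagents that add atoms: none
Why: Nozaki–Hiyama–Kishi coupling (zerovalent nickel inserts into C–I, transfer to trivalent chromium, alkene geometry retained) adds to the aldehyde under Felkin–Anh control with the oxirane C–O anti to the nucleophile, setting C2 as S (2,3-erythro), and the Z-configured alkoxide lactonises to the butenolide.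

Step 9
Reactants: 12 (1R,3Z)-1-[(2S,3S)-3-[(2S)-4-(hydroxymethyl)-5-oxo-2,5-dihydrofuran-2-yl]-2-methyloxiran-2-yl]-4-(4,4,5,5-tetramethyl-1,3,2-dioxaborolan-2-yl)pent-3-en-1-yl acetate
Product: 13 (1R,3Z)-1-[(2S,3S)-3-[(2S)-4-(bromomethyl)-5-oxo-2,5-dihydrofuran-2-yl]-2-methyloxiran-2-yl]-4-(4,4,5,5-tetramethyl-1,3,2-dioxaborolan-2-yl)pent-3-en-1-yl acetate
Conditions: CBr4, PPh3, 2,6-lutidine, CH2Cl2, 0 °C
Reagents that add atoms: carbon tetrabromide, BrC(Br)(Br)Br
Why: Appel bromination converts the primary allylic alcohol into the bromide by SN2 displacement without affecting oxirane, acetate or boronate.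

Step 10
Reactants: 14 tert-butyl(but-3-yn-1-yloxy)dimethylsilane
Product: 16 (3E)-6-[(tert-butyldimethylsilyl)oxy]-4-methylhex-3-en-1-ol, via alkenylalane 15 (not isolated)
Conditions: AlMe3 (2.5 equiv), Cp2ZrCl2 (25 mol%), CH2Cl2, 0 °C → rt; n-BuLi, THF/hexane, −78 °C; oxirane, −78 → 0 °C
Reagents that add atoms: trimethylaluminium (AlMe3), C[Al](C)C; oxirane, C1CO1
Why: Negishi zirconium-catalysed syn-carboalumination places methyl on the internal and aluminium on the terminal alkyne carbon, and the derived alanate opens oxirane with retention, giving the E-trisubstituted alkene (future 11E).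

Step 11
Reactants: 16 (3E)-6-[(tert-butyldimethylsilyl)oxy]-4-methylhex-3-en-1-ol
Product: 17 (3E)-6-[(tert-butyldimethylsilyl)oxy]-4-methylhex-3-en-1-yl 2,4,6-triisopropylbenzoate
Conditions: 2,4,6-triisopropylbenzoic acid, PPh3, DIAD, THF, 0 °C → rt
Reagents that add atoms: 2,4,6-triisopropylbenzoic acid, CC(C)c1cc(C(C)C)c(C(=O)O)c(C(C)C)c1
Why: Mitsunobu esterification of the primary alcohol with the hindered acid gives the benzoate that directs and stabilises the later α-metalation.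

Step 12
Reactants: 17 (3E)-6-[(tert-butyldimethylsilyl)oxy]-4-methylhex-3-en-1-yl 2,4,6-triisopropylbenzoate
Product: 20 (1R,3E)-6-[(tert-butyldimethylsilyl)oxy]-4-methyl-1-[(S)-(4-methylphenyl)sulfinyl]hex-3-en-1-yl 2,4,6-triisopropylbenzoate, via lithiated benzoate 18 (not isolated), via magnesiated benzoate 19 (not isolated)
Conditions: s-BuLi, (+)-sparteine, Et2O, −78 °C, 5 h; MgBr2·OEt2; (−)-menthyl (S)-p-toluenesulfinate, −78 °C → rt; recrystallise
Reagents that add atoms: (1R,2S,5R)-menthyl (S)-4-methylbenzenesulfinate, Cc1ccc(cc1)[S@@](=O)O[C@@H]1C[C@H](C)CC[C@H]1C(C)C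
Why: Hoppe-type sparteine-mediated enantioselective deprotonation ((+)-sparteine removes the pro-R proton) followed by sulfinylation with retention at carbon and inversion at sulfur (Andersen sulfinate) sets C9 as R in a single crystalline diastereomer.

Step 13
Reactants: 20 (1R,3E)-6-[(tert-butyldimethylsilyl)oxy]-4-methyl-1-[(S)-(4-methylphenyl)sulfinyl]hex-3-en-1-yl 2,4,6-triisopropylbenzoate
Product: 21 (1R,3E)-6-hydroxy-4-methyl-1-[(S)-(4-methylphenyl)sulfinyl]hex-3-en-1-yl 2,4,6-triisopropylbenzoate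
Conditions: HF·pyridine, pyridine/THF, 0 °C → rt
Reagents that add atoms: none
Why: Buffered fluoride desilylation frees the primary alcohol without base-induced elimination of the α-acyloxy sulfoxide.

Step 14
Reactants: 21 (1R,3E)-6-hydroxy-4-methyl-1-[(S)-(4-methylphenyl)sulfinyl]hex-3-en-1-yl 2,4,6-triisopropylbenzoate
Product: 22 (1R,3E)-4-methyl-1-[(S)-(4-methylphenyl)sulfinyl]-6-oxohex-3-en-1-yl 2,4,6-triisopropylbenzoate
Conditions: Dess–Martin periodinane, pyridine, CH2Cl2, 0 °C; used at once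
Reagents that add atoms: none
Why: Neutral Dess–Martin oxidation gives the β,γ-unsaturated aldehyde without moving the alkene into conjugation.

Step 15
Reactants: 13 (1R,3Z)-1-[(2S,3S)-3-[(2S)-4-(bromomethyl)-5-oxo-2,5-dihydrofuran-2-yl]-2-methyloxiran-2-yl]-4-(4,4,5,5-tetramethyl-1,3,2-dioxaborolan-2-yl)pent-3-en-1-yl acetate; 22 (1R,3E)-4-methyl-1-[(S)-(4-methylphenyl)sulfinyl]-6-oxohex-3-en-1-yl 2,4,6-triisopropylbenzoate
Product: 23 14-epi seco alcohol (1R,2S,3S,4S,5R,9R,14S; 7Z,11E): trans-fused α-methylene-γ-butyrolactone with free 14-OH, 5-OAc, C8–B(pin) and C9 bearing triisopropylbenzoyloxy and (S)-p-tolylsulfinyl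
Conditions: CrCl2 (6 equiv), THF, 0 °C → rt (bromide and aldehyde added together)
Reagents that add atoms: none
Why: Nozaki–Hiyama-type allylation in which divalent chromium metalates the allylic bromide and the γ-carbon (C1) adds to the aldehyde through a chair transition state anti to the C2 substituent, giving the trans-fused α-methylene lactone (C1 R) and, because the ring fixes an E-type allyl geometry, the 1,14-anti carbinol (14S).

Step 16
Reactants: 23 14-epi seco alcohol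
Product: 24 seco diacetate (1R,2S,3S,4S,5R,9R,14R; 7Z,11E)
Conditions: AcOH, PPh3, DIAD, toluene, 0 °C → rt
Reagents that add atoms: acetic acid, CC(=O)O
Why: Mitsunobu reaction with acetic acid displaces the activated C14 oxygen by SN2 with inversion, giving the natural (14R)-acetate in one operation.

Step 17
Reactants: 24 seco diacetate
Product: 28 michaolide A, via magnesium carbenoid 25 (not isolated), via cyclic boronate complex 26 (not isolated), via macrocyclic allylboronate 27 (not isolated)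
Conditions: i-PrMgCl·LiCl (1.2 equiv), THF, 1 mM, −78 °C, 30 min; −78 → 40 °C, 3 h; then NaBO3·4H2O, THF/H2O, 0 °C → rt
Reagents that add atoms: sodium perborate (NaBO3·4H2O), [Na+].[Na+].O[B-]1(O)OO[B-](O)(O)OO1
Why: Proposed new method: a ring-contractive, macrocyclising 1,2-metallate rearrangement, in which sulfoxide–magnesium exchange gives a configurationally stable α-acyloxyalkylmagnesium carbenoid at C9 (retention) that is captured by the tethered alkenyl-B(pin) to form a 15-membered cyclic boronate complex, whose C8 alkenyl group then shifts from boron to C9 anti to the departing triisopropylbenzoate (inversion at C9, alkene geometry retained), contracting the boracycle to the 14-membered carbocycle before stereoretentive C–B oxidation gives the (9S)-alcohol; the closest known reaction is the intermolecular in-situ homologation of alkenyl pinacol boronates with sulfoxide-derived carbenoids (lithiation–borylation, Matteson-type 1,2-shift), which has not been shown intramolecularly for a macrocycle.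

## Compound list

1 | (2E)-3-methyl-4-oxobut-2-en-1-yl acetate | CC(=O)OC/C=C(\C)C=O | starting material
2 | (2E,4R)-3-methyl-4-[(4,4,5,5-tetramethyl-1,3,2-dioxaborolan-2-yl)oxy]hepta-2,6-dien-1-yl acetate | CC(=O)OC/C=C(\C)[C@H](OB1OC(C)(C)C(C)(C)O1)CC=C | intermediate
3 | (2E,4R)-4-hydroxy-3-methylhepta-2,6-dien-1-yl acetate | CC(=O)OC/C=C(\C)[C@H](O)CC=C | intermediate
4 | (2E,4R)-3-methylhepta-2,6-diene-1,4-diyl diacetate | CC(=O)OC/C=C(\C)[C@H](OC(C)=O)CC=C | intermediate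
5 | (2E,4R)-1-hydroxy-3-methylhepta-2,6-dien-4-yl acetate | OC/C=C(\C)[C@H](OC(C)=O)CC=C | intermediate
6 | (1R)-1-[(2S,3S)-3-(hydroxymethyl)-2-methyloxiran-2-yl]but-3-en-1-yl acetate | OC[C@@H]1O[C@@]1(C)[C@H](OC(C)=O)CC=C | intermediate
7 | (1R,3Z)-1-[(2S,3S)-3-(hydroxymethyl)-2-methyloxiran-2-yl]-4-(4,4,5,5-tetramethyl-1,3,2-dioxaborolan-2-yl)pent-3-en-1-yl acetate | OC[C@@H]1O[C@@]1(C)[C@H](OC(C)=O)C/C=C(\C)B1OC(C)(C)C(C)(C)O1 | intermediate
8 | (1R,3Z)-1-[(2S,3R)-3-formyl-2-methyloxiran-2-yl]-4-(4,4,5,5-tetramethyl-1,3,2-dioxaborolan-2-yl)pent-3-en-1-yl acetate | O=C[C@@H]1O[C@@]1(C)[C@H](OC(C)=O)C/C=C(\C)B1OC(C)(C)C(C)(C)O1 | intermediate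
9 | methyl propiolate | C#CC(=O)OC | starting material
10 | methyl (2Z)-2-(hydroxymethyl)-3-iodoprop-2-enoate | I/C=C(/CO)C(=O)OC | intermediate
11 | methyl (2Z,4S)-4-[(2S,3S)-3-[(1R,3Z)-1-acetoxy-4-(4,4,5,5-tetramethyl-1,3,2-dioxaborolan-2-yl)pent-3-en-1-yl]-3-methyloxiran-2-yl]-4-hydroxy-2-(hydroxymethyl)but-2-enoate | COC(=O)/C(CO)=C\[C@H](O)[C@@H]1O[C@@]1(C)[C@H](OC(C)=O)C/C=C(\C)B1OC(C)(C)C(C)(C)O1 | intermediate
12 | (1R,3Z)-1-[(2S,3S)-3-[(2S)-4-(hydroxymethyl)-5-oxo-2,5-dihydrofuran-2-yl]-2-methyloxiran-2-yl]-4-(4,4,5,5-tetramethyl-1,3,2-dioxaborolan-2-yl)pent-3-en-1-yl acetate | OCC1=C[C@H](OC1=O)[C@@H]2O[C@@]2(C)[C@H](OC(C)=O)C/C=C(\C)B3OC(C)(C)C(C)(C)O3 | intermediate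
13 | (1R,3Z)-1-[(2S,3S)-3-[(2S)-4-(bromomethyl)-5-oxo-2,5-dihydrofuran-2-yl]-2-methyloxiran-2-yl]-4-(4,4,5,5-tetramethyl-1,3,2-dioxaborolan-2-yl)pent-3-en-1-yl acetate | BrCC1=C[C@H](OC1=O)[C@@H]2O[C@@]2(C)[C@H](OC(C)=O)C/C=C(\C)B3OC(C)(C)C(C)(C)O3 | intermediate
14 | tert-butyl(but-3-yn-1-yloxy)dimethylsilane | C#CCCO[Si](C)(C)C(C)(C)C | starting material
15 | [(1E)-4-[(tert-butyldimethylsilyl)oxy]-2-methylbut-1-en-1-yl]dimethylalane | C[Al](C)/C=C(\C)CCO[Si](C)(C)C(C)(C)C | intermediate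
16 | (3E)-6-[(tert-butyldimethylsilyl)oxy]-4-methylhex-3-en-1-ol | OCC/C=C(\C)CCO[Si](C)(C)C(C)(C)C | intermediate
17 | (3E)-6-[(tert-butyldimethylsilyl)oxy]-4-methylhex-3-en-1-yl 2,4,6-triisopropylbenzoate | CC(C)c1cc(C(C)C)c(C(=O)OCC/C=C(\C)CCO[Si](C)(C)C(C)(C)C)c(C(C)C)c1 | intermediate
18 | (1R,3E)-6-[(tert-butyldimethylsilyl)oxy]-1-lithio-4-methylhex-3-en-1-yl 2,4,6-triisopropylbenzoate | CC(C)c1cc(C(C)C)c(C(=O)O[C@H]([Li])C/C=C(\C)CCO[Si](C)(C)C(C)(C)C)c(C(C)C)c1 | intermediate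
19 | (1R,3E)-1-(bromomagnesio)-6-[(tert-butyldimethylsilyl)oxy]-4-methylhex-3-en-1-yl 2,4,6-triisopropylbenzoate | CC(C)c1cc(C(C)C)c(C(=O)O[C@H]([Mg]Br)C/C=C(\C)CCO[Si](C)(C)C(C)(C)C)c(C(C)C)c1 | intermediate
20 | (1R,3E)-6-[(tert-butyldimethylsilyl)oxy]-4-methyl-1-[(S)-(4-methylphenyl)sulfinyl]hex-3-en-1-yl 2,4,6-triisopropylbenzoate | CC(C)c1cc(C(C)C)c(C(=O)O[C@H]([S@@](=O)c2ccc(C)cc2)C/C=C(\C)CCO[Si](C)(C)C(C)(C)C)c(C(C)C)c1 | intermediate
21 | (1R,3E)-6-hydroxy-4-methyl-1-[(S)-(4-methylphenyl)sulfinyl]hex-3-en-1-yl 2,4,6-triisopropylbenzoate | CC(C)c1cc(C(C)C)c(C(=O)O[C@H]([S@@](=O)c2ccc(C)cc2)C/C=C(\C)CCO)c(C(C)C)c1 | intermediate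
22 | (1R,3E)-4-methyl-1-[(S)-(4-methylphenyl)sulfinyl]-6-oxohex-3-en-1-yl 2,4,6-triisopropylbenzoate | CC(C)c1cc(C(C)C)c(C(=O)O[C@H]([S@@](=O)c2ccc(C)cc2)C/C=C(\C)CC=O)c(C(C)C)c1 | intermediate
23 | 14-epi seco alcohol (1R,2S,3S,4S,5R,9R,14S; 7Z,11E; sulfur S): trans-fused α-methylene-γ-butyrolactone, free 14-OH, 5-OAc, C8–B(pin), C9 with triisopropylbenzoyloxy and p-tolylsulfinyl | CC(C)c1cc(C(C)C)c(C(=O)O[C@H]([S@@](=O)c2ccc(C)cc2)C/C=C(\C)C[C@H](O)[C@H]3C(=C)C(=O)O[C@@H]3[C@@H]4O[C@@]4(C)[C@H](OC(C)=O)C/C=C(\C)B5OC(C)(C)C(C)(C)O5)c(C(C)C)c1 | intermediate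
24 | seco diacetate (1R,2S,3S,4S,5R,9R,14R; 7Z,11E; sulfur S): as 23 with inverted 14-OAc | CC(C)c1cc(C(C)C)c(C(=O)O[C@H]([S@@](=O)c2ccc(C)cc2)C/C=C(\C)C[C@@H](OC(C)=O)[C@H]3C(=C)C(=O)O[C@@H]3[C@@H]4O[C@@]4(C)[C@H](OC(C)=O)C/C=C(\C)B5OC(C)(C)C(C)(C)O5)c(C(C)C)c1 | intermediate
25 | magnesium carbenoid: 24 with the C9 sulfinyl group replaced by MgCl (retention) | CC(C)c1cc(C(C)C)c(C(=O)O[C@H]([Mg]Cl)C/C=C(\C)C[C@@H](OC(C)=O)[C@H]2C(=C)C(=O)O[C@@H]2[C@@H]3O[C@@]3(C)[C@H](OC(C)=O)C/C=C(\C)B4OC(C)(C)C(C)(C)O4)c(C(C)C)c1 | intermediate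
26 | cyclic boronate complex: 15-membered boracycle with tetracoordinate boron bound to C8, C9 and pinacolate, C9 still carrying the triisopropylbenzoate; chloromagnesium salt | CC(C)c1cc(C(C)C)c(C(=O)O[C@H]2C/C=C(\C)C[C@@H](OC(C)=O)[C@H]3C(=C)C(=O)O[C@@H]3[C@@H]4O[C@@]4(C)[C@H](OC(C)=O)C/C=C(\C)[B-]25OC(C)(C)C(C)(C)O5)c(C(C)C)c1.Cl[Mg+] | intermediate
27 | macrocyclic allylboronate: (9S)-9-deoxy-9-(4,4,5,5-tetramethyl-1,3,2-dioxaborolan-2-yl)michaolide A | C=C1C(=O)O[C@H]2[C@H]1[C@H](OC(C)=O)C/C(C)=C/C[C@H](B3OC(C)(C)C(C)(C)O3)/C(C)=C/C[C@@H](OC(C)=O)[C@]1(C)O[C@@H]21 | intermediate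
28 | michaolide A | C=C1C(=O)O[C@H]2[C@H]1[C@H](OC(C)=O)C/C(C)=C/C[C@H](O)/C(C)=C/C[C@@H](OC(C)=O)[C@]1(C)O[C@@H]21 | target

## Step count and risks

Total step count: 17. Longest linear sequence: 11 steps (steps 1–6, 8, 9, 15, 16, 17).

Steps most likely to fail:

Step 17 (the proposed ring-contractive 1,2-metallate macrocyclisation). The magnesium carbenoid may oligomerise or decompose before it finds the tethered boronate. The fallback is a Nozaki–Hiyama–Kishi macrocyclisation at the same bond; it sets out from 16 and 13 and comes back at 28. Alcohol 16 is protected (NaH, 4-methoxybenzyl chloride) as the 4-methoxybenzyl ether F1. Desilylation (TBAF) gives alcohol F2, and Dess–Martin oxidation gives aldehyde F3. This is joined to 13 with CrCl2 as in step 15 to give the adduct F4, and Mitsunobu reaction with AcOH gives the diacetate F5. Iododeboronation with retention (NIS, MeCN) gives the vinyl iodide F6. DDQ removes the benzyl ether to give alcohol F7, and Dess–Martin oxidation gives the iodo aldehyde F8. This is closed with CrCl2/NiCl2 (cat.) in DMSO/THF at 2 mM, with a chiral sulfonamide ligand to favour 9S, to give 28 after separation from its C9 epimer.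

Step 15 (chromium-mediated union). The β,γ-unsaturated aldehyde may enolise or isomerise, and facial control at C1/C14 may be poor. The fallback replaces the Barbier process by a catalysed allylboration with an isolated reagent; it sets out from 13 and 22 and comes back at 23. Bromide 13 is borylated (B2pin2, Pd2(dba)3 cat., DMSO) to the allylboronate F9. This adds to 22 under Sc(OTf)3 catalysis (toluene, −78 → 0 °C) through the same chair arrangement and gives 23 after aqueous work-up.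

Step 16 (Mitsunobu inversion at C14). Elimination towards C1 or C13 may compete with substitution. The fallback is a redox inversion; it sets out from 23 and comes back at 24. Dess–Martin oxidation gives the C14 ketone F10. Reduction with (S)-Me-CBS/catecholborane (toluene, −78 °C) gives the (14R)-alcohol F11, which is acetylated (Ac2O, DMAP) to 24.

## Further compounds

F1 | step 17 | 1-[({(3E)-6-[(tert-butyldimethylsilyl)oxy]-4-methylhex-3-en-1-yl}oxy)methyl]-4-methoxybenzene | COc1ccc(COCC/C=C(\C)CCO[Si](C)(C)C(C)(C)C)cc1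
F2 | step 17 | (3E)-6-[(4-methoxybenzyl)oxy]-3-methylhex-3-en-1-ol | COc1ccc(COCC/C=C(\C)CCO)cc1
F3 | step 17 | (3E)-6-[(4-methoxybenzyl)oxy]-3-methylhex-3-enal | COc1ccc(COCC/C=C(\C)CC=O)cc1
F4 | step 17 | 14-epi seco alcohol with C9 4-methoxybenzyl ether (1R,2S,3S,4S,5R,14S; 7Z,11E), C8–B(pin) | COc1ccc(COCC/C=C(\C)C[C@H](O)[C@H]2C(=C)C(=O)O[C@@H]2[C@@H]3O[C@@]3(C)[C@H](OC(C)=O)C/C=C(\C)B4OC(C)(C)C(C)(C)O4)cc1
F5 | step 17 | seco diacetate with C9 4-methoxybenzyl ether (14R), C8–B(pin) | COc1ccc(COCC/C=C(\C)C[C@@H](OC(C)=O)[C@H]2C(=C)C(=O)O[C@@H]2[C@@H]3O[C@@]3(C)[C@H](OC(C)=O)C/C=C(\C)B4OC(C)(C)C(C)(C)O4)cc1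
F6 | step 17 | seco diacetate with C9 4-methoxybenzyl ether and (7E)-C8 iodide | COc1ccc(COCC/C=C(\C)C[C@@H](OC(C)=O)[C@H]2C(=C)C(=O)O[C@@H]2[C@@H]3O[C@@]3(C)[C@H](OC(C)=O)C/C=C(\C)I)cc1
F7 | step 17 | seco diacetate with free C9 primary alcohol and (7E)-C8 iodide | OCC/C=C(\C)C[C@@H](OC(C)=O)[C@H]1C(=C)C(=O)O[C@@H]1[C@@H]2O[C@@]2(C)[C@H](OC(C)=O)C/C=C(\C)I
F8 | step 17 | seco diacetate with C9 aldehyde and (7E)-C8 iodide | O=CC/C=C(\C)C[C@@H](OC(C)=O)[C@H]1C(=C)C(=O)O[C@@H]1[C@@H]2O[C@@]2(C)[C@H](OC(C)=O)C/C=C(\C)I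
F9 | step 15 | (1R,3Z)-1-[(2S,3S)-2-methyl-3-[(2S)-5-oxo-4-[(4,4,5,5-tetramethyl-1,3,2-dioxaborolan-2-yl)methyl]-2,5-dihydrofuran-2-yl]oxiran-2-yl]-4-(4,4,5,5-tetramethyl-1,3,2-dioxaborolan-2-yl)pent-3-en-1-yl acetate | CC1(C)OB(CC2=C[C@H](OC2=O)[C@@H]3O[C@@]3(C)[C@H](OC(C)=O)C/C=C(\C)B4OC(C)(C)C(C)(C)O4)OC1(C)C
F10 | step 16 | C14 ketone of seco alcohol 23 | CC(C)c1cc(C(C)C)c(C(=O)O[C@H]([S@@](=O)c2ccc(C)cc2)C/C=C(\C)CC(=O)[C@H]3C(=C)C(=O)O[C@@H]3[C@@H]4O[C@@]4(C)[C@H](OC(C)=O)C/C=C(\C)B5OC(C)(C)C(C)(C)O5)c(C(C)C)c1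
F11 | step 16 | (14R)-seco alcohol (C14 epimer of 23) | CC(C)c1cc(C(C)C)c(C(=O)O[C@H]([S@@](=O)c2ccc(C)cc2)C/C=C(\C)C[C@@H](O)[C@H]3C(=C)C(=O)O[C@@H]3[C@@H]4O[C@@]4(C)[C@H](OC(C)=O)C/C=C(\C)B5OC(C)(C)C(C)(C)O5)c(C(C)C)c1
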